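**Retrosynthetic overview**

1. The target is reached from 3',5'-bis(benzyloxy)-5,6,7,8,4'-pentamethoxyflavone by C3 hydroxylation (C3 lithiation, borylation, oxidation), O-methylation and hydrogenolysis of the two benzyl ethers.
2. That flavone is cut at O1–C8a, C4–C4a and O1–C2 into 3,4,5,6-tetramethoxybenzyne and the ring B arylpropiolic acid. The strategy rests on ring A carrying methoxy groups on all of C5, C6, C7 and C8: its two remaining atoms, the neighbours C4a (bonded to C4) and C8a (bonded to O1), are the two carbons of an aryne with a mirror plane through the middle of its triple bond, so either sense of addition gives the same ring A.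
3. The aryne precursor, an o-silylaryl triflate, comes from 1,2,3,4-tetramethoxybenzene via the phenol, bromination at the only free carbon, O-silylation, retro-Brook shift and triflation.
4. The propiolic acid comes from methyl 3,5-dihydroxy-4-methoxybenzoate by benzylation, reduction and re-oxidation to the aldehyde, and Corey–Fuchs homologation with CO2 trapping.
5. Ring order: rings A and B are bought as benzenes; ring C (the 4-pyranone) is the only ring built, in the key step.

Key step: step 10

Assumption: 1,2,3,4-tetramethoxybenzene and methyl 3,5-dihydroxy-4-methoxybenzoate are bought; the target has no stereocentre, so no stereocontrol is planned.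

**Route**

Step 1
Reactants: 1 1,2,3,4-tetramethoxybenzene
Product: 4 2,3,4,5-tetramethoxyphenol, via aryllithium 2 (not isolated), via dimethyl arylboronate 3 (not isolated)
Conditions: n-BuLi, TMEDA, THF, 0 °C; B(OMe)3, −78 °C → rt; AcOH, 30% H2O2, 0 °C → rt
Reagents that add atoms: hydrogen peroxide, OO (oxygen of 4); n-butyllithium, [Li]CCCC and trimethyl borate, COB(OC)OC (atoms of 2 and 3 only)
Why: Methoxy-directed ortho-lithiation at one of the two equivalent free positions, borylation and oxidative C–B to C–O conversion (directed ortho-metalation, borylation–oxidation) should give the phenol.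

Step 2
Reactants: 4 2,3,4,5-tetramethoxyphenol
Product: 5 2-bromo-3,4,5,6-tetramethoxyphenol
Conditions: NBS (1.0 equiv), CH2Cl2, −40 → 0 °C, dark
Reagents that add atoms: N-bromosuccinimide, O=C1CCC(=O)N1Br
Why: The ring has one unsubstituted carbon, ortho to the hydroxyl group, so electrophilic aromatic bromination can take place only there.

Step 3
Reactants: 5 2-bromo-3,4,5,6-tetramethoxyphenol
Product: 6 (2-bromo-3,4,5,6-tetramethoxyphenoxy)trimethylsilane
Conditions: HMDS, THF, reflux; evaporate, use crude
Reagents that add atoms: hexamethyldisilazane, C[Si](C)(C)N[Si](C)(C)C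
Why: O-silylation of a phenol with HMDS gives the aryl silyl ether and only ammonia beside it, which sets up the silyl migration.

Step 4
Reactants: 6 (2-bromo-3,4,5,6-tetramethoxyphenoxy)trimethylsilane
Product: 9 2,3,4,5-tetramethoxy-6-(trimethylsilyl)phenyl trifluoromethanesulfonate, via ortho-silyloxy aryllithium 7 (not isolated), via lithium ortho-silylphenoxide 8 (not isolated)
Conditions: n-BuLi, THF, −100 → −80 °C; Tf2O, −100 → −78 °C
Reagents that add atoms: trifluoromethanesulfonic anhydride, O=S(=O)(OS(=O)(=O)C(F)(F)F)C(F)(F)F; n-butyllithium, [Li]CCCC (lithium of 7 and 8 only)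
Why: Bromine–lithium exchange gives an aryllithium that undergoes a 1,3 O→C silyl shift (retro-Brook rearrangement) to the lithium phenoxide, which is triflated in the same flask, the standard way to o-silylaryl triflates.

Step 5
Reactants: 10 methyl 3,5-dihydroxy-4-methoxybenzoate
Product: 11 methyl 3,5-bis(benzyloxy)-4-methoxybenzoate
Conditions: BnBr (2.4 equiv), K2CO3, DMF, 60 °C
Reagents that add atoms: benzyl bromide, BrCc1ccccc1
Why: Williamson etherification of both phenols masks them as benzyl ethers that survive the organolithium, fluoride and amide-base steps and fall off by hydrogenolysis at the end.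

Step 6
Reactants: 11 methyl 3,5-bis(benzyloxy)-4-methoxybenzoate
Product: 12 [3,5-bis(benzyloxy)-4-methoxyphenyl]methanol
Conditions: LiAlH4, THF, 0 °C → rt; H2O, aq NaOH work-up
Reagents that add atoms: none
Why: Hydride reduction of the aryl ester to the benzylic alcohol is used because direct partial reduction to the aldehyde is unreliable, and the ethers are inert to LiAlH4.

Step 7
Reactants: 12 [3,5-bis(benzyloxy)-4-methoxyphenyl]methanol
Product: 13 3,5-bis(benzyloxy)-4-methoxybenzaldehyde
Conditions: activated MnO2 (excess), CH2Cl2, rt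
Reagents that add atoms: none
Why: MnO2 oxidises benzylic alcohols to aldehydes selectively and should stop at the aldehyde.

Step 8
Reactants: 13 3,5-bis(benzyloxy)-4-methoxybenzaldehyde
Product: 14 1,3-bis(benzyloxy)-5-(2,2-dibromoethenyl)-2-methoxybenzene
Conditions: CBr4, PPh3, CH2Cl2, 0 °C
Reagents that add atoms: carbon tetrabromide, BrC(Br)(Br)Br
Why: The first stage of the Corey–Fuchs reaction (Wittig-type dibromo-olefination with the ylide from PPh3 and CBr4) adds the one carbon needed for the alkyne.

Step 9
Reactants: 14 1,3-bis(benzyloxy)-5-(2,2-dibromoethenyl)-2-methoxybenzene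
Product: 16 3-[3,5-bis(benzyloxy)-4-methoxyphenyl]prop-2-ynoic acid, via lithium acetylide 15 (not isolated)
Conditions: n-BuLi (2.2 equiv), THF, −78 °C; CO2, −78 °C → rt; aq HCl, 0 °C
Reagents that add atoms: carbon dioxide, O=C=O; n-butyllithium, [Li]CCCC (lithium of 15 only)
Why: The second stage of the Corey–Fuchs reaction (bromine–lithium exchange, Fritsch–Buttenberg–Wiechell shift, deprotonation) gives the lithium acetylide, whose carboxylation with CO2 gives the propiolic acid directly.

Step 10
Reactants: 9 2,3,4,5-tetramethoxy-6-(trimethylsilyl)phenyl trifluoromethanesulfonate; 16 3-[3,5-bis(benzyloxy)-4-methoxyphenyl]prop-2-ynoic acid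
Product: 19 2-[3,5-bis(benzyloxy)-4-methoxyphenyl]-5,6,7,8-tetramethoxy-4H-chromen-4-one, via tetramethoxybenzyne 17 (not isolated), via o-hydroxyaryl ynone 18 (not isolated)
Conditions: 9 (1.5 equiv), CsF (4 equiv), THF, 125 °C, sealed tube
Reagents that add atoms: none
Why: Fluoride removes the silyl group of 9 and triflate departs to give the symmetric aryne 17, to which the caesium carboxylate of 16 adds through oxygen (O1–C8a); the resulting aryl anion, ortho to the ester oxygen, attacks its own acyl carbon through a four-membered transition state and the acyl C–O bond breaks, leaving the phenoxide of o-hydroxyaryl ynone 18 (C4–C4a). The closest known reaction type is the insertion of arynes into the C–O bond of carboxylic acids, which with arylpropiolic acids is known to run on to flavones. Ring C then closes by 6-endo-dig conjugate addition of the phenoxide oxygen to the alkyne carbon that bears ring B (O1–C2), and C3 takes up the proton that the acid supplied. No stereocentre is formed. Regioselectivity of the aryne addition is not needed, because the two aryne carbons of 17 are equivalent and each is flanked by a methoxy group. What the step needs is acyl transfer faster than protonation of the aryl anion, helped by the high temperature and by the acid being the limiting component, and 6-endo over 5-exo closure, secured because attack at the β-carbon of the ynone is the Michael mode and leads to the conjugated 4-pyranone.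

Step 11
Reactants: 19 2-[3,5-bis(benzyloxy)-4-methoxyphenyl]-5,6,7,8-tetramethoxy-4H-chromen-4-one
Product: 22 2-[3,5-bis(benzyloxy)-4-methoxyphenyl]-3-hydroxy-5,6,7,8-tetramethoxy-4H-chromen-4-one, via 3-lithioflavone 20 (not isolated), via flavon-3-yl dimethyl boronate 21 (not isolated)
Conditions: LiN(iPr)2 (LDA, 1.3 equiv), THF, −78 °C; B(OMe)3, −78 °C → rt; AcOH, 30% H2O2, 0 °C → rt
Reagents that add atoms: hydrogen peroxide, OO (oxygen of 22); LiN(iPr)2, [Li]N(C(C)C)C(C)C and trimethyl borate, COB(OC)OC (atoms of 20 and 21 only)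
Why: C3–H is the only ring C hydrogen and lies next to the carbonyl group, so carbonyl-assisted deprotonation with LDA at −78 °C, borate trapping and peroxide oxidation (the known flavone C3 lithiation–borylation–oxidation) should give the flavonol.

Step 12
Reactants: 22 2-[3,5-bis(benzyloxy)-4-methoxyphenyl]-3-hydroxy-5,6,7,8-tetramethoxy-4H-chromen-4-one
Product: 23 2-[3,5-bis(benzyloxy)-4-methoxyphenyl]-3,5,6,7,8-pentamethoxy-4H-chromen-4-one
Conditions: MeI, K2CO3, acetone, reflux
Reagents that add atoms: iodomethane, CI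
Why: The 3-hydroxyl is the only free OH and is acidic, so Williamson O-methylation should be clean.

Step 13
Reactants: 23 2-[3,5-bis(benzyloxy)-4-methoxyphenyl]-3,5,6,7,8-pentamethoxy-4H-chromen-4-one
Product: 24 3',5'-dihydroxy-3,5,6,7,8,4'-hexamethoxyflavone
Conditions: H2 (1 atm), 10% Pd/C, EtOAc–MeOH, rt
Reagents that add atoms: none
Why: Catalytic hydrogenolysis cleaves the two aryl benzyl ethers, while the methyl ethers and the tetrasubstituted C2=C3 bond of the chromone should not react at ambient pressure and temperature.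

**Compound list**

1 | 1,2,3,4-tetramethoxybenzene | COc1ccc(OC)c(OC)c1OC | starting material
2 | (2,3,4,5-tetramethoxyphenyl)lithium | [Li]c1cc(OC)c(OC)c(OC)c1OC | intermediate
3 | dimethyl (2,3,4,5-tetramethoxyphenyl)boronate | COB(OC)c1cc(OC)c(OC)c(OC)c1OC | intermediate
4 | 2,3,4,5-tetramethoxyphenol | COc1cc(O)c(OC)c(OC)c1OC | intermediate
5 | 2-bromo-3,4,5,6-tetramethoxyphenol | COc1c(Br)c(O)c(OC)c(OC)c1OC | intermediate
6 | (2-bromo-3,4,5,6-tetramethoxyphenoxy)trimethylsilane | COc1c(Br)c(O[Si](C)(C)C)c(OC)c(OC)c1OC | intermediate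
7 | [3,4,5,6-tetramethoxy-2-(trimethylsilyloxy)phenyl]lithium | COc1c([Li])c(O[Si](C)(C)C)c(OC)c(OC)c1OC | intermediate
8 | lithium 2,3,4,5-tetramethoxy-6-(trimethylsilyl)phenoxide | COc1c([Si](C)(C)C)c([O-])c(OC)c(OC)c1OC.[Li+] | intermediate
9 | 2,3,4,5-tetramethoxy-6-(trimethylsilyl)phenyl trifluoromethanesulfonate | COc1c(OC)c(OC)c(OC)c(OS(=O)(=O)C(F)(F)F)c1[Si](C)(C)C | intermediate
10 | methyl 3,5-dihydroxy-4-methoxybenzoate | COC(=O)c1cc(O)c(OC)c(O)c1 | starting material
11 | methyl 3,5-bis(benzyloxy)-4-methoxybenzoate | COC(=O)c1cc(OCc2ccccc2)c(OC)c(OCc2ccccc2)c1 | intermediate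
12 | [3,5-bis(benzyloxy)-4-methoxyphenyl]methanol | OCc1cc(OCc2ccccc2)c(OC)c(OCc2ccccc2)c1 | intermediate
13 | 3,5-bis(benzyloxy)-4-methoxybenzaldehyde | O=Cc1cc(OCc2ccccc2)c(OC)c(OCc2ccccc2)c1 | intermediate
14 | 1,3-bis(benzyloxy)-5-(2,2-dibromoethenyl)-2-methoxybenzene | BrC(Br)=Cc1cc(OCc2ccccc2)c(OC)c(OCc2ccccc2)c1 | intermediate
15 | {[3,5-bis(benzyloxy)-4-methoxyphenyl]ethynyl}lithium | [Li]C#Cc1cc(OCc2ccccc2)c(OC)c(OCc2ccccc2)c1 | intermediate
16 | 3-[3,5-bis(benzyloxy)-4-methoxyphenyl]prop-2-ynoic acid | OC(=O)C#Cc1cc(OCc2ccccc2)c(OC)c(OCc2ccccc2)c1 | intermediate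
17 | 3,4,5,6-tetramethoxybenzyne (1,2-didehydro-3,4,5,6-tetramethoxybenzene) | COC1=C(OC)C(OC)=C(OC)C#C1 | intermediate
18 | 3-[3,5-bis(benzyloxy)-4-methoxyphenyl]-1-(2-hydroxy-3,4,5,6-tetramethoxyphenyl)prop-2-yn-1-one | COc1c(OCc2ccccc2)cc(C#CC(=O)c2c(O)c(OC)c(OC)c(OC)c2OC)cc1OCc1ccccc1 | intermediate
19 | 2-[3,5-bis(benzyloxy)-4-methoxyphenyl]-5,6,7,8-tetramethoxy-4H-chromen-4-one | COc1c(OCc2ccccc2)cc(-c2cc(=O)c3c(OC)c(OC)c(OC)c(OC)c3o2)cc1OCc1ccccc1 | intermediate
20 | {2-[3,5-bis(benzyloxy)-4-methoxyphenyl]-5,6,7,8-tetramethoxy-4-oxo-4H-chromen-3-yl}lithium | COc1c(OCc2ccccc2)cc(-c2oc3c(OC)c(OC)c(OC)c(OC)c3c(=O)c2[Li])cc1OCc1ccccc1 | intermediate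
21 | dimethyl {2-[3,5-bis(benzyloxy)-4-methoxyphenyl]-5,6,7,8-tetramethoxy-4-oxo-4H-chromen-3-yl}boronate | COB(OC)c1c(-c2cc(OCc3ccccc3)c(OC)c(OCc3ccccc3)c2)oc2c(OC)c(OC)c(OC)c(OC)c2c1=O | intermediate
22 | 2-[3,5-bis(benzyloxy)-4-methoxyphenyl]-3-hydroxy-5,6,7,8-tetramethoxy-4H-chromen-4-one | COc1c(OCc2ccccc2)cc(-c2oc3c(OC)c(OC)c(OC)c(OC)c3c(=O)c2O)cc1OCc1ccccc1 | intermediate
23 | 2-[3,5-bis(benzyloxy)-4-methoxyphenyl]-3,5,6,7,8-pentamethoxy-4H-chromen-4-one | COc1c(OCc2ccccc2)cc(-c2oc3c(OC)c(OC)c(OC)c(OC)c3c(=O)c2OC)cc1OCc1ccccc1 | intermediate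
24 | 3',5'-dihydroxy-3,5,6,7,8,4'-hexamethoxyflavone | COc1c(O)cc(-c2oc3c(OC)c(OC)c(OC)c(OC)c3c(=O)c2OC)cc1O | target

**Step count and risks**

Total step count: 13. Longest linear sequence: 9 steps (steps 5 to 13, from 10 to 24); the ring A branch (steps 1 to 4) joins at step 10.

Steps most likely to fail:

Step 10. The aryl anion formed after carboxylate addition may be protonated by unreacted acid before acyl transfer, which would stop the sequence at the aryl ester stage. The propiolate may also lose CO2 at the reaction temperature, and the phenoxide may be arylated by a second aryne. If open-chain 18 merely accumulates, Et2NH in EtOH should close it 6-endo through the enaminone. The fallback proper builds ring C from an acetophenone in place of the aryne; it sets out from phenol 4 and aldehyde 13 and comes back at flavone 19. C-acetylation of 4 ortho to the hydroxyl group with AcOH and BF3·OEt2 at 90 °C should give 1-(2-hydroxy-3,4,5,6-tetramethoxyphenyl)ethanone F1. Claisen–Schmidt condensation of F1 with 13 (KOH, EtOH, rt) should give (E)-3-[3,5-bis(benzyloxy)-4-methoxyphenyl]-1-(2-hydroxy-3,4,5,6-tetramethoxyphenyl)prop-2-en-1-one F2. Oxidative cyclisation of F2 with catalytic I2 in DMSO at 130 °C should give 19.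

Step 11. The 3-lithio species may open by β-elimination of the C8a phenoxide (the reverse of the ring closure), or the amide base may deprotonate a benzylic OCH2 group. The fallback oxidises the C2=C3 bond instead of metalating it; it sets out from flavone 19 and comes back at flavonol 22. Epoxidation of 19 with dimethyldioxirane in acetone–CH2Cl2 at 0 °C should give racemic 2-[3,5-bis(benzyloxy)-4-methoxyphenyl]-2,3-epoxy-5,6,7,8-tetramethoxychroman-4-one F3. Catalytic p-TsOH in CH2Cl2 should then open the epoxide at C2 and, after loss of the C3 proton, give 22.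

Step 2. NBS may act as an oxidant on the penta-oxygenated ring (oxidative demethylation towards a quinone) instead of substituting at carbon. The fallback installs silicon by directed ortho-lithiation and avoids any electrophilic halogen; it sets out from phenol 4 and comes back at silyl triflate 9, bypassing steps 2 to 4. Addition of 4 to isopropyl isocyanate (Et3N, CH2Cl2) should give 2,3,4,5-tetramethoxyphenyl N-isopropylcarbamate F4. N-silylation in the flask (TMSOTf, TMEDA, Et2O), carbamate-directed ortho-lithiation (n-BuLi, TMEDA, −78 °C), TMSCl quench and aqueous work-up should give 2,3,4,5-tetramethoxy-6-(trimethylsilyl)phenyl N-isopropylcarbamate F5. Carbamate cleavage with Et2NH and DBU in MeCN at 40 °C, followed by PhNTf2 in the same flask, should give 9.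

**Further compounds**

F1 | step 10 | 1-(2-hydroxy-3,4,5,6-tetramethoxyphenyl)ethanone | CC(=O)c1c(O)c(OC)c(OC)c(OC)c1OC
F2 | step 10 | (E)-3-[3,5-bis(benzyloxy)-4-methoxyphenyl]-1-(2-hydroxy-3,4,5,6-tetramethoxyphenyl)prop-2-en-1-one | COc1c(OCc2ccccc2)cc(/C=C/C(=O)c2c(O)c(OC)c(OC)c(OC)c2OC)cc1OCc1ccccc1
F3 | step 11 | racemic 2-[3,5-bis(benzyloxy)-4-methoxyphenyl]-2,3-epoxy-5,6,7,8-tetramethoxychroman-4-one (cis-fused epoxide, one enantiomer drawn) | COc1c(OCc2ccccc2)cc([C@]23O[C@H]2C(=O)c2c(OC)c(OC)c(OC)c(OC)c2O3)cc1OCc1ccccc1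
F4 | step 2 | 2,3,4,5-tetramethoxyphenyl N-isopropylcarbamate | COc1cc(OC(=O)NC(C)C)c(OC)c(OC)c1OC
F5 | step 2 | 2,3,4,5-tetramethoxy-6-(trimethylsilyl)phenyl N-isopropylcarbamate | COc1c([Si](C)(C)C)c(OC(=O)NC(C)C)c(OC)c(OC)c1OC
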